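(Readings and results are simulated from invented constants; the scatter is artificial.)

The constants of this flask were hidden from me, so I began with what the readings give without them: how fast product disappears once Z has stopped feeding it.

| setting | winter | dawn | flask |
|---|---|---|---|
| Z | 0.070 M | 0.11 M | 0.050 M |
| L | 2.5 mM (held) | 2.5 mM (held) | 2.5 mM (held) |
| remark | run made earlier | run made earlier |  |
| time |  |  | 30 min |

* amount of J and G together at 30 min, in percent of the Z charged
* concentration of E in solution at 30 min, in percent of saturation

- J is meant together with its G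
- solid, in amounts per volume of the solution: G
- what was read earlier has a scatter of 1.5 percentage points, one standard deviation
- at the start none of L is in solution
- E is what L becomes in solution

winter run (percent of the Z charged)

| time / min | J / % | G / % | Z / % |
|---|---|---|---|
| 2.50 | 72 | 69 | 29 |
| 4.00 | 87 | 84 | 11 |
| 6.00 | 93 | 96 | 5 |
| 8.00 | 96 | 96 | 2 |
| 12.0 | 96 | 96 | 1 |
| 20.0 | 93 | 91 | 0 |
| 30.0 | 90 | 92 | 0 |

dawn run (percent of the Z charged)

| time / min | J / % | G / % | Z / % |
|---|---|---|---|
| 4.00 | 85 | 83 | 16 |
| 8.00 | 97 | 95 | 3 |
| 12.0 | 97 | 97 | 0 |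
| 15.0 | 100 | 96 | 0 |
| 20.0 | 97 | 93 | 2 |
| 25.0 | 97 | 95 | 3 |
| 30.0 | 96 | 96 | 0 |

The J column already counts G. In the winter run, the row at 12.0 min shows Z at 1 % and J at 96 %, and the last row shows J at 90 %. That run therefore lost a fraction 0.00333 min⁻¹ of its charge. The dawn run, between the same times, went from 97 % to 96 %, a fraction 5.56 × 10⁻⁴ min⁻¹. Each reading scatters by 1.5 percentage points, so I took the two runs together as one rough reading.

I assumed that the loss runs through dissolved J, held by the crystals at one level, so that it is equal per litre whatever the charge. Each fraction times its charge, averaged, gave 0.147 mM min⁻¹. I call this the drain: J lost per minute and per litre while crystals stand. Divided by a charge, it gives the fraction of that charge lost per minute.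

For this flask, with 0.050 M of Z, that fraction is 0.00294 min⁻¹. Over 30 min I reckoned 8.83 % of the charge gone, so y near 91.2 %.

The forecast gave 88 % for y, lower than my figure, on the ground of “roughly constant absolute loss”, and 99.5 % for E.

The flask gave 89.2 % and 99.9 %.

    L ⇌ E, rate k1*(csat - [E]) (kL = 1.30 s⁻¹)
    Z + E ⇌ J (K = 220 M⁻¹, k = 4.10 M⁻¹ s⁻¹)
    E + J → Q (k = 1.70 M⁻¹ s⁻¹)
    G ⇌ J, rate k4*(cs4 - [J]) while solid is left; crystals form when [J] > cs4 (solubility = 0.530 mM, k = 0.400 s⁻¹)

The drain was the loss of E + J to Q, one part of the shortfall: this flask without that step gave 98.1 % against 89.2 %. The limit of solubility of J and the hour of the reading together kept that loss this small: this flask gave 3.03 % without the limit and 17.0 % when read ten times later. By 30 min this flask had 8.90 % of its charge in Q, beside the 8.83 % reckoned, and Z, the limiting reagent, kept 1.9 %. Read at 50 min, the same drain gives 14.7 % of the charge, and that flask held Q at 14.2 %.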